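(The runs are simulated from invented constants, noise included.)

Thursday's run reads Zb and Zd together at 64.7% of the Za charged at 15.0 min, and one minus its starting [Ze]/[Za] is 66.0%. Monday's run reads 25.6% at 15.0 min, against 25.0% from its own start.

| flask | Za | Ze | remark | time |
|---|---|---|---|---|
| Thursday's | 0.10 M | 0.034 M | run made earlier |  |
| Monday's | 0.10 M | 0.075 M | run made earlier |  |
| Saturday's | 0.20 M | 0.050 M | run made earlier |  |
| flask | 0.10 M | 0.0500 M |  | 25 min |

| run | time / min | Zb / % | Zd / % |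
|---|---|---|---|
| Thursday's | 0.833 | 12.0 | 0.5 |
| Thursday's | 1.33 | 17.2 | 3.0 |
| Thursday's | 2.50 | 22.4 | 8.9 |
| Thursday's | 4.00 | 24.7 | 18.3 |
| Thursday's | 6.00 | 21.3 | 28.7 |
| Thursday's | 10.0 | 12.7 | 47.9 |
| Thursday's | 15.0 | 5.2 | 59.5 |
| Monday's | 0.833 | 8.5 | 0.3 |
| Monday's | 1.33 | 9.6 | 1.4 |
| Monday's | 2.50 | 10.9 | 4.7 |
| Monday's | 4.00 | 10.2 | 8.6 |
| Monday's | 6.00 | 7.9 | 14.5 |
| Monday's | 10.0 | 3.7 | 20.3 |
| Monday's | 15.0 | 2.0 | 23.6 |
| Saturday's | 0.833 | 12.7 | 1.2 |
| Saturday's | 2.00 | 22.5 | 5.7 |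
| Saturday's | 4.00 | 26.8 | 19.3 |
| Saturday's | 8.00 | 19.0 | 44.2 |
| Saturday's | 15.0 | 5.4 | 66.2 |

(each reading ± 0.5 percentage points)

* the best time, 25 min at the latest, for Zb
* the amount of Zb, in percent of the Za charged, at that time

- a reading or a percentage of Zd counts all its forms, free or not

So I read Ze as removing Za one to one. In the new flask Ze is the limiting reagent of that loss. How much can go on through Zb? The usable share, one minus the starting [Ze]/[Za], is 50.0% in this flask.

How much of that share stands as Zb at the top? Thursday's highest reading, 24.7%, is 0.374 of its usable share. Monday's highest reading gives 0.436, so the two runs differ in this ratio. I keep Thursday's, whose [Ze] is nearer to this flask's than Monday's, and my estimate for this flask is 18.7%.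

When? The highest readings fall at 4.00 min on Thursday and 2.50 min on Monday. Interpolating on [Ze], I expect 3.41 min.

The forecast, “an estimate by interpolation”, says 19.5% at 3.2 min, higher than my figure.

The flask gives 18.2% of Zb at 3.55 min.

    Za → Zb (k = 0.00420 s⁻¹)
    Zb → Zc (k = 0.00440 s⁻¹)
    Zc → Zd (k = 0.0750 s⁻¹)
    Za + Ze → Zg (k = 1.00 M⁻¹ s⁻¹)
    Zf ⇌ Zd, rate k5*(cs5 - [Zd]) while solid is left; crystals form when [Zd] > cs5 (solubility = 11.0 mM, k = 0.200 s⁻¹)

At 0.138 min in this flask, Za goes to Zg 5.9 times as fast as to Zb, and half of that loss is done by 0.138 min, far shorter than the 2.8 min half-life of Za by the making of Zb; Zg ends at 50.0%, the 50.0% that the usable share leaves. For the neighbour with 0.060 M of Za, the starting ratio gives a usable share of 16.7%, but 5.06% of its Ze is still there at 25.0 min; counting that gives 20.9%, and its Zd stands at 20.8% at that time.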